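**Retrosynthetic overview** (lignan numbering: guaiacyl unit C7–C9, central syringyl unit C7'–C9', glycerol unit C7''–C9''; ring A = O, C7, C8, C8', C9'; ring B = O, C7', C8', C8, C9)
The route rests on the ring-fusion carbon C8' of the cis-fused 3,7-dioxabicyclo[3.3.0]octane: it carries C8, C9' and the syringyl-bearing C7', so it can start as the inner carbon of an aryl alkyne tied through C9'–O to the allylic ether carbon C7.
A gold catalyst with an N-oxide turns C7' into the aryl ketone and C8' into a carbene that takes both vinyl carbons (C8–C8', C8'–C9); this closes ring A and a fused cyclopropane in one step.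
Strain release (Cloke–Wilson) then moves C9 from C8' to the ketone oxygen to give ring B as a 2-aryl-4,5-dihydrofuran; hydrogenation from the convex face sets C8' and the endo C7' and frees the syringyl phenol.
The side chain is cut at the C8''–O aryl ether and at C7''–C8'': phenol alkylation with a chloroacetyl oxazolidinone, Evans syn aldol with O-silyl syringaldehyde (threo, 7''R,8''R), hydride removal of the auxiliary, desilylation.
The enyne comes from (R)-1-guaiacylallyl alcohol (vinyl Grignard, Sharpless kinetic resolution), propargyl bromide and a Sonogashira coupling with O-benzyl-4-bromosyringol; ring order: ring A with the cyclopropane (step 7), then ring B (step 8).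

Key step: step 7

Assumption: (S)-4-benzyl-3-(chloroacetyl)oxazolidin-2-one is taken as a purchasable reagent (otherwise one N-acylation of (S)-4-benzyloxazolidin-2-one with chloroacetyl chloride).
Remark: the guaiacyl phenol is carried as a triisopropylsilyl ether (stable to the alkoxide of step 4 and to hydrogenation); the phenol of the alkyne arene is a benzyl ether, which step 9 removes.

**Step 1**
Reactants: 1 vanillin
Product: 2 3-methoxy-4-(triisopropylsilyloxy)benzaldehyde
Conditions: TIPSCl, imidazole, DMF, rt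
Reagents that add atoms: triisopropylsilyl chloride, CC(C)[Si](Cl)(C(C)C)C(C)C
Why: Silylation of the phenol; the hindered aryl silyl ether is chosen to survive Grignard, alkoxide and hydrogenation conditions.

**Step 2**
Reactants: 2 3-methoxy-4-(triisopropylsilyloxy)benzaldehyde; 3 vinylmagnesium bromide
Product: 4 rac-1-[3-methoxy-4-(triisopropylsilyloxy)phenyl]prop-2-en-1-ol
Conditions: THF, −78 → 0 °C; aq NH4Cl
Reagents that add atoms: none
Why: Grignard 1,2-addition to the aldehyde; the carbinol centre (C7) is racemic at this stage.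

**Step 3**
Reactants: 4 rac-1-[3-methoxy-4-(triisopropylsilyloxy)phenyl]prop-2-en-1-ol
Product: 5 (R)-1-[3-methoxy-4-(triisopropylsilyloxy)phenyl]prop-2-en-1-ol
Conditions: Ti(Oi-Pr)4, D-(−)-diisopropyl tartrate, t-BuOOH (0.65 equiv), 4 Å MS, CH2Cl2, −20 °C, run past half conversion
Reagents that add atoms: none
Why: Sharpless kinetic resolution: with the D-(−)-tartrate the (S)-carbinol is epoxidised faster, so the (R)-alcohol (C7 of the target) should be recovered enantioenriched.

**Step 4**
Reactants: 5 (R)-1-[3-methoxy-4-(triisopropylsilyloxy)phenyl]prop-2-en-1-ol; 6 propargyl bromide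
Product: 8 (R)-1-[3-methoxy-4-(triisopropylsilyloxy)phenyl]allyl propargyl ether, via sodium alkoxide 7 (not isolated)
Conditions: NaH, THF, 0 °C; then 6, n-Bu4NI (cat.), 0 °C → rt
Reagents that add atoms: none
Why: Williamson etherification of the secondary alkoxide with SN2-reactive propargyl bromide; no bond to C7 is broken, so R is kept, and THF without DMF spares the aryl silyl ether.

**Step 5**
Reactants: 9 4-bromo-2,6-dimethoxyphenol
Product: 10 2-(benzyloxy)-5-bromo-1,3-dimethoxybenzene
Conditions: BnBr, K2CO3, DMF, rt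
Reagents that add atoms: benzyl bromide, BrCc1ccccc1
Why: Williamson O-benzylation of the phenoxide.

**Step 6**
Reactants: 8 (R)-1-[3-methoxy-4-(triisopropylsilyloxy)phenyl]allyl propargyl ether; 10 2-(benzyloxy)-5-bromo-1,3-dimethoxybenzene
Product: 11 (R)-1-[3-methoxy-4-(triisopropylsilyloxy)phenyl]allyl 3-[4-(benzyloxy)-3,5-dimethoxyphenyl]prop-2-yn-1-yl ether
Conditions: Pd(PhCN)2Cl2 (3 mol%), [HP(t-Bu)3]BF4 (6 mol%), CuI (2 mol%), i-Pr2NH, dioxane, rt
Reagents that add atoms: none
Why: Sonogashira coupling; the bulky electron-rich phosphine lets zerovalent palladium insert into the electron-rich aryl bromide at room temperature, so the allylic ether and the vinyl group are left alone.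

**Step 7**
Reactants: 11 (R)-1-[3-methoxy-4-(triisopropylsilyloxy)phenyl]allyl 3-[4-(benzyloxy)-3,5-dimethoxyphenyl]prop-2-yn-1-yl ether
Product: 13 [(1R,4R,5R)-4-[3-methoxy-4-(triisopropylsilyloxy)phenyl]-3-oxabicyclo[3.1.0]hexan-1-yl][4-(benzyloxy)-3,5-dimethoxyphenyl]methanone (guaiacyl group trans to the cyclopropane CH2), via α-oxo gold carbene 12 (not isolated)
Conditions: IPrAuNTf2 (5 mol%; IPr = 1,3-bis(2,6-diisopropylphenyl)imidazol-2-ylidene), 8-methylquinoline N-oxide (1.3 equiv, slow addition), 4 Å MS, ClCH2CH2Cl, rt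
Reagents that add atoms: 8-methylquinoline N-oxide, Cc1cccc2ccc[n+]([O-])c12
Why: The cationic gold complex activates the alkyne and the N-oxide adds to C7', the carbon polarised both by the propargylic C9'–O bond and by the electron-rich arene; loss of 8-methylquinoline leaves the α-oxo gold carbene 12 with C7' already a ketone and the carbene at C8'. The carbene adds across the tethered vinyl group, C8' bonding to the inner carbon C8 in a 5-exo sense (ring A: O, C7, C8, C8', C9') and to C9 in a 3-exo closure (cyclopropane C8, C8', C9); the other order of events, 5-exo-dig enyne cyclisation followed by oxidation of the cyclopropyl gold carbene at C7', ends at the same ketone. The closest known reaction type is the gold-catalysed N-oxide oxidation/cyclopropanation of heteroatom-tethered 1,6-enynes that carry an aryl alkyne. C8 and C8' are set relative to C7: in the envelope-like transition state the guaiacyl group lies pseudo-equatorial, so the methylene C9 should form on the face of ring A anti to it, and the cis fusion that a three-membered ring demands then fixes C8'. The step needs oxygen at C7' only (secured by the matched polarisation), capture of the carbene by the alkene before a second oxidation, a 1,2-hydride shift from C9' or attack by the guaiacyl ring (secured by the five-membered tether and slow addition of a hindered N-oxide), and the anti facial selectivity just described.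

**Step 8**
Reactants: 13 the cyclopropyl ketone of step 7
Product: 15 (3aS,4R)-1-[4-(benzyloxy)-3,5-dimethoxyphenyl]-4-[3-methoxy-4-(triisopropylsilyloxy)phenyl]-3a,4-dihydro-3H,6H-furo[3,4-c]furan (C7'=C8' enol ether; 7R,8S), via γ-iodo magnesium enolate 14 (not isolated)
Conditions: MgI2 (1.0 equiv), THF–toluene, 70 °C
Reagents that add atoms: none
Why: Proposed new method: magnesium held between the ketone and the ring A oxygen should let iodide open this acceptor-only cyclopropane by SN2 attack at the unhindered methylene C9 (breaking C8'–C9), and the γ-iodo enolate 14 should then close through oxygen (5-exo-tet O-alkylation, ring B) under thermodynamic control to the aryl-conjugated enol ether with C8 untouched; the closest known reaction types are the iodide- or Lewis-acid-promoted Cloke–Wilson rearrangement of doubly activated or donor-substituted acylcyclopropanes and the MgI2-mediated opening of aryl cyclopropyl ketones to γ-iodo enolates used in ring expansions with imines.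

**Step 9**
Reactants: 15 the bicyclic enol ether of step 8
Product: 17 4-[(1S,3aS,4R,6aS)-4-[3-methoxy-4-(triisopropylsilyloxy)phenyl]tetrahydro-1H,3H-furo[3,4-c]furan-1-yl]-2,6-dimethoxyphenol (7R,8S,7'S,8'S; syringyl endo), via debenzylated enol ether 16 (not isolated)
Conditions: H2 (3 bar), 10% Pd/C, NaHCO3, EtOAc, rt
Reagents that add atoms: none
Why: Heterogeneous hydrogenation with hydrogenolysis of the benzyl ether: syn addition of H2 to the tetrasubstituted enol ether from the face that carries H–C8 (ring A bends away from it) gives the cis ring fusion (C8' S) and puts H–C7' exo, so the syringyl ring is endo (C7' S).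

**Step 10**
Reactants: 17 the phenol of step 9; 18 (S)-4-benzyl-3-(chloroacetyl)oxazolidin-2-one
Product: 19 (S)-4-benzyl-3-{2-[4-((1S,3aS,4R,6aS)-4-[3-methoxy-4-(triisopropylsilyloxy)phenyl]tetrahydro-1H,3H-furo[3,4-c]furan-1-yl)-2,6-dimethoxyphenoxy]acetyl}oxazolidin-2-one
Conditions: K2CO3, n-Bu4NI (cat.), acetone, rt
Reagents that add atoms: none
Why: Williamson-type SN2 displacement on the α-chloro imide by the syringyl phenoxide with iodide catalysis; carbonate at room temperature should leave the para-hydroxybenzylic C7'–O bond and the imide intact.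

**Step 11**
Reactants: 20 syringaldehyde
Product: 21 4-(tert-butyldimethylsilyloxy)-3,5-dimethoxybenzaldehyde
Conditions: TBSCl, imidazole, DMF, rt
Reagents that add atoms: tert-butyldimethylsilyl chloride, CC(C)(C)[Si](C)(C)Cl
Why: Silylation of the phenol so that both phenols can be freed together at the end.

**Step 12**
Reactants: 19 the aryloxyacetyl imide of step 10; 21 4-(tert-butyldimethylsilyloxy)-3,5-dimethoxybenzaldehyde
Product: 23 (S)-4-benzyl-3-[(2S,3R)-3-[4-(tert-butyldimethylsilyloxy)-3,5-dimethoxyphenyl]-3-hydroxy-2-(aryloxy)propanoyl]oxazolidin-2-one (aryloxy = the furofuran-substituted 2,6-dimethoxyphenoxy group of 19), via dibutylboron Z-enolate 22 (not isolated)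
Conditions: n-Bu2BOTf, Et3N, CH2Cl2, −78 → 0 °C; then 21, −78 → 0 °C; pH 7 buffer, MeOH, 30% H2O2, 0 °C
Reagents that add atoms: none
Why: Evans syn aldol (glycolate variant): the Z-boron enolate reacts through a closed Zimmerman–Traxler transition state on the face away from the benzyl group of the (S)-auxiliary, which sets C8'' and C7'' syn (threo) in the sense that reads 7''R,8''R after reduction.

**Step 13**
Reactants: 23 the aldol adduct of step 12
Product: 24 (1R,2R)-1-[4-(tert-butyldimethylsilyloxy)-3,5-dimethoxyphenyl]-2-(aryloxy)propane-1,3-diol (aryloxy as in 23)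
Conditions: LiBH4, THF–MeOH, 0 °C
Reagents that add atoms: none
Why: Hydride reduction of the N-acyl oxazolidinone (reductive removal of the auxiliary) gives the primary alcohol C9'' without touching C7'' or C8''.

**Step 14**
Reactants: 24 the bis-silyl ether of step 13
Product: 25 (1R,2R)-1-(4-hydroxy-3,5-dimethoxyphenyl)-2-{4-[(1S,3aS,4R,6aS)-4-(4-hydroxy-3-methoxyphenyl)tetrahydro-1H,3H-furo[3,4-c]furan-1-yl]-2,6-dimethoxyphenoxy}propane-1,3-diol (CNP0317965.1)
Conditions: n-Bu4NF, AcOH, THF, 0 °C
Reagents that add atoms: none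
Why: Fluoride cleavage of both aryl silyl ethers; buffering with acetic acid should prevent phenoxide-driven quinone methide formation at the para-hydroxybenzylic centres C7, C7' and C7''.

**Compound list**
1 | vanillin | COc1cc(C=O)ccc1O | starting material
2 | 3-methoxy-4-(triisopropylsilyloxy)benzaldehyde | COc1cc(C=O)ccc1O[Si](C(C)C)(C(C)C)C(C)C | intermediate
3 | vinylmagnesium bromide | C=C[Mg]Br | starting material
4 | rac-1-[3-methoxy-4-(triisopropylsilyloxy)phenyl]prop-2-en-1-ol | COc1cc(C(O)C=C)ccc1O[Si](C(C)C)(C(C)C)C(C)C | intermediate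
5 | (R)-1-[3-methoxy-4-(triisopropylsilyloxy)phenyl]prop-2-en-1-ol | COc1cc([C@H](O)C=C)ccc1O[Si](C(C)C)(C(C)C)C(C)C | intermediate
6 | propargyl bromide | BrCC#C | starting material
7 | sodium (R)-1-[3-methoxy-4-(triisopropylsilyloxy)phenyl]prop-2-en-1-olate | COc1cc([C@H]([O-])C=C)ccc1O[Si](C(C)C)(C(C)C)C(C)C.[Na+] | intermediate
8 | (R)-1-[3-methoxy-4-(triisopropylsilyloxy)phenyl]allyl propargyl ether | COc1cc([C@H](OCC#C)C=C)ccc1O[Si](C(C)C)(C(C)C)C(C)C | intermediate
9 | 4-bromo-2,6-dimethoxyphenol | COc1cc(Br)cc(OC)c1O | starting material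
10 | 2-(benzyloxy)-5-bromo-1,3-dimethoxybenzene | COc1cc(Br)cc(OC)c1OCc1ccccc1 | intermediate
11 | (R)-1-[3-methoxy-4-(triisopropylsilyloxy)phenyl]allyl 3-[4-(benzyloxy)-3,5-dimethoxyphenyl]prop-2-yn-1-yl ether | COc1cc([C@H](OCC#Cc2cc(OC)c(OCc3ccccc3)c(OC)c2)C=C)ccc1O[Si](C(C)C)(C(C)C)C(C)C | intermediate
12 | α-oxo gold carbene (IPr-gold bound to C8', ketone at C7', bistriflimide counter-ion) | COc1cc([C@H](OCC(=[Au]c2n(-c3c(C(C)C)cccc3C(C)C)cc[n+]2-c2c(C(C)C)cccc2C(C)C)C(=O)c2cc(OC)c(OCc3ccccc3)c(OC)c2)C=C)ccc1O[Si](C(C)C)(C(C)C)C(C)C.O=S(=O)([N-]S(=O)(=O)C(F)(F)F)C(F)(F)F | intermediate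
13 | [(1R,4R,5R)-4-[3-methoxy-4-(triisopropylsilyloxy)phenyl]-3-oxabicyclo[3.1.0]hexan-1-yl][4-(benzyloxy)-3,5-dimethoxyphenyl]methanone | COc1cc([C@@H]2OC[C@@]3(C(=O)c4cc(OC)c(OCc5ccccc5)c(OC)c4)C[C@@H]23)ccc1O[Si](C(C)C)(C(C)C)C(C)C | intermediate
14 | γ-iodo magnesium enolate (ring A with CH2I on C8 and the exocyclic iodomagnesium enolate on C8'; enolate geometry not defined) | COc1cc([C@@H]2OCC(=C(O[Mg]I)c3cc(OC)c(OCc4ccccc4)c(OC)c3)[C@H]2CI)ccc1O[Si](C(C)C)(C(C)C)C(C)C | intermediate
15 | (3aS,4R)-1-[4-(benzyloxy)-3,5-dimethoxyphenyl]-4-[3-methoxy-4-(triisopropylsilyloxy)phenyl]-3a,4-dihydro-3H,6H-furo[3,4-c]furan | COc1cc([C@@H]2OCC3=C(c4cc(OC)c(OCc5ccccc5)c(OC)c4)OC[C@@H]23)ccc1O[Si](C(C)C)(C(C)C)C(C)C | intermediate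
16 | 4-[(3aS,4R)-4-[3-methoxy-4-(triisopropylsilyloxy)phenyl]-3a,4-dihydro-3H,6H-furo[3,4-c]furan-1-yl]-2,6-dimethoxyphenol | COc1cc([C@@H]2OCC3=C(c4cc(OC)c(O)c(OC)c4)OC[C@@H]23)ccc1O[Si](C(C)C)(C(C)C)C(C)C | intermediate
17 | 4-[(1S,3aS,4R,6aS)-4-[3-methoxy-4-(triisopropylsilyloxy)phenyl]tetrahydro-1H,3H-furo[3,4-c]furan-1-yl]-2,6-dimethoxyphenol | COc1cc([C@@H]2OC[C@@H]3[C@H]2CO[C@@H]3c2cc(OC)c(O)c(OC)c2)ccc1O[Si](C(C)C)(C(C)C)C(C)C | intermediate
18 | (S)-4-benzyl-3-(chloroacetyl)oxazolidin-2-one | O=C(CCl)N1[C@@H](Cc2ccccc2)COC1=O | starting material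
19 | aryloxyacetyl imide: (S)-4-benzyl-3-{2-[4-(furofuranyl)-2,6-dimethoxyphenoxy]acetyl}oxazolidin-2-one | COc1cc([C@@H]2OC[C@@H]3[C@H]2CO[C@@H]3c2cc(OC)c(OCC(=O)N3[C@@H](Cc4ccccc4)COC3=O)c(OC)c2)ccc1O[Si](C(C)C)(C(C)C)C(C)C | intermediate
20 | syringaldehyde | COc1cc(C=O)cc(OC)c1O | starting material
21 | 4-(tert-butyldimethylsilyloxy)-3,5-dimethoxybenzaldehyde | COc1cc(C=O)cc(OC)c1O[Si](C)(C)C(C)(C)C | intermediate
22 | dibutylboron Z-enolate of 19 | COc1cc([C@@H]2OC[C@@H]3[C@H]2CO[C@@H]3c2cc(OC)c(O/C=C(\OB(CCCC)CCCC)N3[C@@H](Cc4ccccc4)COC3=O)c(OC)c2)ccc1O[Si](C(C)C)(C(C)C)C(C)C | intermediate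
23 | (S)-4-benzyl-3-[(2S,3R)-3-[4-(tert-butyldimethylsilyloxy)-3,5-dimethoxyphenyl]-3-hydroxy-2-(aryloxy)propanoyl]oxazolidin-2-one | COc1cc([C@@H]2OC[C@@H]3[C@H]2CO[C@@H]3c2cc(OC)c(O[C@H](C(=O)N3[C@@H](Cc4ccccc4)COC3=O)[C@H](O)c3cc(OC)c(O[Si](C)(C)C(C)(C)C)c(OC)c3)c(OC)c2)ccc1O[Si](C(C)C)(C(C)C)C(C)C | intermediate
24 | (1R,2R)-1-[4-(tert-butyldimethylsilyloxy)-3,5-dimethoxyphenyl]-2-(aryloxy)propane-1,3-diol, guaiacyl phenol as triisopropylsilyl ether | COc1cc([C@@H]2OC[C@@H]3[C@H]2CO[C@@H]3c2cc(OC)c(O[C@H](CO)[C@H](O)c3cc(OC)c(O[Si](C)(C)C(C)(C)C)c(OC)c3)c(OC)c2)ccc1O[Si](C(C)C)(C(C)C)C(C)C | intermediate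
25 | CNP0317965.1, (7R,8S,7'S,8'S,7''R,8''R) | COc1cc([C@@H]2OC[C@@H]3[C@H]2CO[C@@H]3c2cc(OC)c(O[C@H](CO)[C@H](O)c3cc(OC)c(O)c(OC)c3)c(OC)c2)ccc1O | target

**Step count and risks**
Total: 14 steps. Longest linear sequence: 12 steps (1, 2, 3, 4, 6, 7, 8, 9, 10, 12, 13, 14 from vanillin).

Most likely to fail:

1. Step 8 (proposed new method). The acceptor-only cyclopropane with an electron-rich aroyl group may resist opening, the magnesium enolate may reclose on carbon or expel the ring A oxygen by β-elimination, and the Lewis acid may start to cleave the benzyl ether (harmless, since step 9 removes it). Fallback with known chemistry, setting out from 13: Me3SiI in CH2Cl2 at −78 °C followed by aqueous NaHCO3 (the established silyl iodide cleavage of cyclopropyl ketones, attack at the methylene) should give the γ-iodo ketone F1 as a mixture of C8' epimers. Silver-assisted solvolysis with carbonyl participation (AgBF4, 2,6-lutidine, aqueous acetone) should then close ring B to the cyclic hemiketal F2; only the cis-fused hemiketal can form and C8' equilibrates through the enol. Dehydration with pyridinium p-toluenesulfonate in warm toluene over molecular sieves returns to the route at 15.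

2. Step 7. The carbene may be diverted by a 1,2-hydride shift from C9', by a second oxidation or by attack of the guaiacyl ring; the doubly activated C7–O bond may ionise at the Lewis-acidic catalyst; the facial selectivity relative to C7 may be poor. Fallback that changes the carbene source and brings in the arene later, setting out from 8: Cp*RuCl(cod) (cat.) and Me3SiCHN2 in dioxane at 60 °C should convert the terminal alkyne into a ruthenium vinylcarbene at C8' that cyclopropanates the tethered vinyl group, giving the (Z)-1-[2-(trimethylsilyl)vinyl]-3-oxabicyclo[3.1.0]hexane F3. Ozonolysis (O3, CH2Cl2, −78 °C; PPh3) gives the cyclopropanecarbaldehyde F4. The aryllithium made from 10 (n-BuLi, THF, −78 °C) adds to it to give the carbinol F5 (both C7' epimers), and Dess–Martin periodinane with NaHCO3 returns to the route at 13.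

3. Step 9. Hydrogenolysis of the benzylic C7–O or C7'–O bonds may compete, the tetrasubstituted enol ether may reduce slowly, and double-bond migration on palladium may erode C7'. Fallback, setting out from 15: ionic hydrogenation (Et3SiH, CF3CO2H, CH2Cl2, −78 → −40 °C) protonates C8' to the cis-fused aryl oxocarbenium ion and delivers hydride to C7' from the convex face, giving the endo-syringyl benzyl ether F6. Transfer hydrogenolysis (Pd/C, cyclohexa-1,4-diene, EtOAc–EtOH, rt) then removes the benzyl group and returns to the route at 17.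

**Further compounds**
F1 | step 8 | γ-iodo ketone: [(2R,3R)-4-aroyl-3-(iodomethyl)-2-aryl-tetrahydrofuran, C8' epimers] | COc1cc([C@@H]2OCC(C(=O)c3cc(OC)c(OCc4ccccc4)c(OC)c3)[C@H]2CI)ccc1O[Si](C(C)C)(C(C)C)C(C)C
F2 | step 8 | cis-fused cyclic hemiketal (C7' hydroxyl, anomeric centre not defined) | COc1cc([C@@H]2OC[C@@H]3[C@H]2COC3(O)c2cc(OC)c(OCc3ccccc3)c(OC)c2)ccc1O[Si](C(C)C)(C(C)C)C(C)C
F3 | step 7 | (1S,4R,5R)-4-[3-methoxy-4-(triisopropylsilyloxy)phenyl]-1-[(Z)-2-(trimethylsilyl)vinyl]-3-oxabicyclo[3.1.0]hexane | COc1cc([C@@H]2OC[C@@]3(/C=C\[Si](C)(C)C)C[C@@H]23)ccc1O[Si](C(C)C)(C(C)C)C(C)C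
F4 | step 7 | (1R,4R,5R)-4-[3-methoxy-4-(triisopropylsilyloxy)phenyl]-3-oxabicyclo[3.1.0]hexane-1-carbaldehyde | COc1cc([C@@H]2OC[C@@]3(C=O)C[C@@H]23)ccc1O[Si](C(C)C)(C(C)C)C(C)C
F5 | step 7 | [4-(benzyloxy)-3,5-dimethoxyphenyl][(1R,4R,5R)-4-[3-methoxy-4-(triisopropylsilyloxy)phenyl]-3-oxabicyclo[3.1.0]hexan-1-yl]methanol (C7' epimers) | COc1cc([C@@H]2OC[C@@]3(C(O)c4cc(OC)c(OCc5ccccc5)c(OC)c4)C[C@@H]23)ccc1O[Si](C(C)C)(C(C)C)C(C)C
F6 | step 9 | (1S,3aS,4R,6aS)-1-[4-(benzyloxy)-3,5-dimethoxyphenyl]-4-[3-methoxy-4-(triisopropylsilyloxy)phenyl]tetrahydro-1H,3H-furo[3,4-c]furan | COc1cc([C@@H]2OC[C@@H]3[C@H]2CO[C@@H]3c2cc(OC)c(OCc3ccccc3)c(OC)c2)ccc1O[Si](C(C)C)(C(C)C)C(C)C
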